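**Strategy.** The ten-membered ring is not cyclised from a chain; it is unzipped from a cyclohexane. Carbons C5–C10 (germacrane numbering; C1/C10 = epoxide, C7 = isopropenyl carbon) are the ring of (S)-carvone, and C1–C4 are inserted between C10 and C5 by an anionic oxy-Cope rearrangement of a 5,10-cis-dialkenylcyclohexanol. The step exploits the 1,5-relation of the C5 oxygen to the C1–C10 epoxide and the C3 oxygen. In one operation it forms C2–C3 and the ring, the (Z)-C1=C10 olefin (future cis-epoxide), the C3 stereocentre by chair transfer from a (Z)-enol ether, and a regiodefined C4=C5 enolate. The precursor is a pentasubstituted cyclohexanol made by a vinyl-shift semipinacol.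

Key step: step 13

**Remarks (assumptions on the chemistry).**
- Ring carbons carry germacrane numbers in every compound: C1/C10 epoxide (C10 bears CH3), C2 H2, C3 (O-angeloyl), C4 (CH3, OH), C5 (OAc), C6 H2, C7 (isopropenyl), C8 (O-angeloyl), C9 (OAc). Carvone C1/C2/C3/C4/C5/C6 become C9/C10/C5/C6/C7/C8.
- β is the ring face that carries the isopropenyl group in a flat ring drawing, α the other. In this notation the target is 3β,8β-bis(angeloyloxy)-5β,9β-diacetoxy-1β,10β-epoxy-4α-hydroxy (4β-CH3).
- PMB = 4-methoxybenzyl, PMP = 4-methoxyphenyl, TBS = tert-butyldimethylsilyl, TES = triethylsilyl, angeloyl = (Z)-2-methylbut-2-enoyl.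
- Compounds 1, 2, 7, 14 and 29 are taken as commercial. All selectivities below are expectations, not results.

**Route**

Step 1
Reactants: 1 4-methoxybenzyl alcohol; 2 allyl bromide
Product: 4 (Z)-prop-1-enyl 4-methoxybenzyl ether, via allyl 4-methoxybenzyl ether 3 (not isolated)
Conditions: KOtBu (1.1 equiv), DMSO, 20 °C; then KOtBu (1.5 equiv), 25–40 °C
Reagents that add atoms: none
Why: Williamson etherification of the potassium alkoxide is followed by KOtBu/DMSO prototropic isomerisation of the allyl ether through the cis-configured oxyallyl anion, which should give the (Z)-propenyl ether.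

Step 2
Reactants: 4 (Z)-prop-1-enyl 4-methoxybenzyl ether
Product: 6 (Z)-2-bromo-1-(4-methoxybenzyloxy)prop-1-ene, via 1,2-dibromopropyl 4-methoxybenzyl ether 5 (not isolated)
Conditions: Br2 (1.0 equiv), CH2Cl2, −78 °C; then DBU, −78 → 20 °C; chromatography on Et3N-deactivated silica
Reagents that add atoms: bromine, BrBr
Why: Bromination–dehydrobromination: Br2 adds to the enol ether at −78 °C much faster than to the anisole ring, DBU removes HBr from the α-bromo ether through the oxocarbenium ion, and the isomer with Br cis to O is the one carried on (any isomer with Br trans to O is harmless, because its lithio derivative destroys itself by anti β-elimination in step 12).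

Step 3
Reactants: 7 (S)-(+)-carvone
Product: 9 trans-6-hydroxycarvone (8α-OH), via potassium dienolate 8 (not isolated)
Conditions: KHMDS, THF, −78 °C; then 2-(phenylsulfonyl)-3-phenyloxaziridine, −78 °C; AcOH quench
Reagents that add atoms: 2-(phenylsulfonyl)-3-phenyloxaziridine, O=S(=O)(c1ccccc1)N1OC1c1ccccc1
Why: Kinetic α′-deprotonation at C8 and enolate hydroxylation with the N-sulfonyloxaziridine, in which the oxidant should approach anti to the adjacent isopropenyl group and give the trans (8α) alcohol.

Step 4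
Reactants: 9 trans-6-hydroxycarvone
Product: 10 cis-6-(4-methoxyphenoxy)carvone (8β-OPMP)
Conditions: 4-methoxyphenol, PPh3, DIAD, toluene, 0 → 20 °C
Reagents that add atoms: 4-methoxyphenol, COc1ccc(O)cc1
Why: Mitsunobu etherification, an SN2 displacement of the oxyphosphonium ion that the adjacent carbonyl group accelerates, inverts C8 and installs in the same operation the 8β aryl ether that serves as protecting group.

Step 5
Reactants: 10 cis-6-(4-methoxyphenoxy)carvone
Product: 11 5α,10α-epoxy ketone
Conditions: 30% H2O2, LiOH (0.2 equiv), MeOH, −10 °C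
Reagents that add atoms: hydrogen peroxide, OO
Why: Weitz–Scheffer nucleophilic epoxidation of the enone, in which hydroperoxide should add to C5 anti to the ring substituents; the epoxide configuration is of no consequence because both centres are erased in steps 6 and 7, and the C8–H is pseudo-equatorial and therefore slow to epimerise.

Step 6
Reactants: 11 5α,10α-epoxy ketone
Product: 12 transposed allylic alcohol (5α-OH, C9=C10)
Conditions: N2H4·H2O (3 equiv), AcOH (0.2 equiv), MeOH, 0 → 20 °C, degassed
Reagents that add atoms: none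
Why: Wharton transposition: the epoxy hydrazone opens to an alkenyl diazene that loses N2, which moves the oxygen from C9 to C5 and the double bond to C9=C10 without touching C7 or C8.

Step 7
Reactants: 12 transposed allylic alcohol
Product: 13 4-aryloxy enone (C5 ketone, C9=C10, 8β-OPMP)
Conditions: DMP, CH2Cl2, 0 → 20 °C
Reagents that add atoms: none
Why: Periodinane oxidation of the secondary allylic alcohol should give the transposed enone without affecting the aryl ether or the olefins.

Step 8
Reactants: 13 4-aryloxy enone; 14 vinylmagnesium bromide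
Product: 15 tertiary bis-allylic alcohol (5β-OH, 5α-vinyl)
Conditions: CeCl3 (additive), THF, −78 °C; H2O work-up
Reagents that add atoms: none
Why: Cerium-assisted 1,2-addition of the Grignard reagent; axial attack on the half-chair (isopropenyl pseudo-equatorial, aryloxy pseudo-axial on the β face) from the α face should give the 5β-hydroxy-5α-vinyl carbinol.

Step 9
Reactants: 15 tertiary bis-allylic alcohol
Product: 16 9β,10β-epoxy alcohol
Conditions: VO(acac)2 (5 mol%), t-BuOOH (1.2 equiv), CH2Cl2, 0 °C
Reagents that add atoms: tert-butyl hydroperoxide, CC(C)(C)OO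
Why: Vanadium-catalysed hydroxyl-directed epoxidation should deliver oxygen to the trisubstituted ring olefin on the face of the tertiary hydroxyl (β), while the monosubstituted vinyl group and the remote isopropenyl group react far more slowly.

Step 10
Reactants: 16 9β,10β-epoxy alcohol
Product: 17 β-hydroxy ketone (C5 ketone, C10 quaternary with β-CH3 and α-vinyl, 9β-OH)
Conditions: BF3·OEt2 (0.3 equiv), CH2Cl2, −78 → −40 °C
Reagents that add atoms: none
Why: Semipinacol rearrangement of the 2,3-epoxy alcohol: the Lewis acid opens the epoxide at tertiary C10, and the vinyl group, antiperiplanar to the breaking C10–O bond, migrates from C5 to C10 with inversion, which sets the quaternary centre and leaves the 9β-hydroxyl.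

Step 11
Reactants: 17 β-hydroxy ketone
Product: 18 9β-TBS-oxy ketone
Conditions: TBSOTf, 2,6-lutidine, CH2Cl2, −78 → 0 °C
Reagents that add atoms: tert-butyldimethylsilyl triflate, CC(C)(C)[Si](C)(C)OS(=O)(=O)C(F)(F)F
Why: Silyl triflate silylation of the hindered secondary alcohol under non-nucleophilic buffering avoids retro-aldol cleavage of the β-hydroxy ketone.

Step 12
Reactants: 6 (Z)-2-bromo-1-(4-methoxybenzyloxy)prop-1-ene; 18 9β-TBS-oxy ketone
Product: 20 5,10-cis-dialkenylcyclohexanol, via alkenyllithium 19 (not isolated)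
Conditions: 6 (1.6 equiv), t-BuLi (3.2 equiv), Et2O, −78 °C; then 18, THF, −78 °C; H2O
Reagents that add atoms: none
Why: Bromine–lithium exchange with retention gives the O-chelated β-alkoxyvinyllithium (Li cis to O), which should add to the ketone chair that has the C10 methyl axial (isopropenyl and OTBS equatorial) from the α face, anti to that methyl (axial attack), so that the new alkenyl group is cis to the C10 vinyl group and the hydroxyl is β.

Step 13
Reactants: 20 5,10-cis-dialkenylcyclohexanol
Product: 23 triethylsilyl enol ether of the (Z)-cyclodec-1(10)-en-5-one, via potassium alkoxide 21 (not isolated), via potassium enolate 22 (not isolated)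
Conditions: KHMDS (1.2 equiv), 18-crown-6, THF, −78 → 0 °C; then Et3SiCl, −78 °C
Reagents that add atoms: chlorotriethylsilane, CC[Si](Cl)(CC)CC
Why: The potassium alkoxide 21 undergoes a concerted, charge-accelerated [3,3]-sigmatropic shift (anionic oxy-Cope rearrangement, the known ring-expanding reaction of 1,2-dialkenylcyclohexanols) that breaks C5–C10, forms C2–C3 and leaves the C4=C5 enolate 22, which is O-silylated at −78 °C. The ten-membered ring is closed not end to end but by four-atom ring expansion through a six-membered chair transition state that is cis-fused to the cyclohexane chair. In the only low-energy chair of 21 (C7 isopropenyl and C9 OTBS equatorial, C5 alkenyl axial and anti to the axial C10 methyl, C10 vinyl equatorial) C9 is pseudo-axial in that transition state, so C9 and C2 should end up cis on C1=C10 (Z), whereas the flipped chair that would give the E olefin carries three syn-axial β substituents. The (Z)-enol ether places the PMB-oxy group pseudo-axial on the bond-forming carbon, and with the chair fixed by the C5/C10 configuration this should be transferred to the 3β C–O bond of the target. The enolate is formed regiospecifically between C4 and C5 with C3 and C6 trans, which is what step 14 needs. The step needs chair-over-boat selectivity, which the cyclohexane template secures, and it must outrun E1cB loss of PMB-oxide from the β-alkoxy enolate, which is addressed by running the shift cold and silylating at once.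

Step 14
Reactants: 23 triethylsilyl enol ether
Product: 25 4α-triethylsilyloxy ketone (4β-CH3), via silyloxy epoxide 24 (not isolated)
Conditions: DMDO (1.05 equiv), acetone/CH2Cl2, −78 → 20 °C
Reagents that add atoms: dimethyldioxirane, CC1(C)OO1
Why: Rubottom oxidation: the dioxirane epoxidises the electron-rich tetrasubstituted enol ether much faster than the other olefins and the silyloxy epoxide rearranges by 1,4-silyl shift; A(1,3) strain with the O-silyl group should place C3–H in the enol plane and the C2–C3 ring bond perpendicular to it, so that peripheral attack anti to that bond gives the 4α oxygen.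

Step 15
Reactants: 25 4α-triethylsilyloxy ketone
Product: 26 5β-alcohol
Conditions: i-Bu2AlH, CH2Cl2, −78 °C; aq Rochelle salt
Reagents that add atoms: none
Why: Non-chelating hydride reduction of the α-silyloxy ketone under Felkin–Anh (polar) control: with the C4–OSi dipole opposed to the carbonyl group and the C3–C4 ring bond perpendicular to it, hydride should add from the ring periphery anti to C3 and give the 5β alcohol.

Step 16
Reactants: 26 5β-alcohol
Product: 27 5β-acetate
Conditions: Ac2O, pyridine, DMAP (cat.), CH2Cl2, 20 °C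
Reagents that add atoms: acetic anhydride, CC(=O)OC(C)=O
Why: DMAP-catalysed acetylation of the only free hydroxyl group.

Step 17
Reactants: 27 5β-acetate
Product: 28 3β,8β-diol
Conditions: (NH4)2Ce(NO3)6 (5 equiv), pyridine, MeCN/H2O 9:1, 0 °C
Reagents that add atoms: none
Why: Oxidative deprotection: cerium(IV) oxidises both electron-rich arenes by single-electron transfer and water releases the C3 hydroxyl from the PMB ether and the C8 hydroxyl from the PMP ether, while the silyl ethers, the acetate and the unactivated olefins should survive the buffered medium at 0 °C.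

Step 18
Reactants: 28 3β,8β-diol; 29 angelic acid
Product: 31 3β,8β-bis-angelate, via angelic 2,4,6-trichlorobenzoic anhydride 30 (not isolated)
Conditions: 29 (6 equiv), 2,4,6-Cl3C6H2COCl, Et3N, toluene, 20 °C; then 28, 80 °C
Reagents that add atoms: none
Why: Yamaguchi esterification through the mixed anhydride acylates hindered secondary alcohols with angelic acid without a nucleophilic catalyst, which should avoid Z → E (angelate → tiglate) isomerisation, and the tertiary C4 oxygen is still silylated.

Step 19
Reactants: 31 3β,8β-bis-angelate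
Product: 32 4α,9β-diol
Conditions: HF·pyridine, pyridine/THF, 0 → 20 °C
Reagents that add atoms: none
Why: Fluoride-mediated cleavage of the secondary TBS and tertiary TES ethers under mildly acidic conditions that should not promote acyl migration from C8 to C9.

Step 20
Reactants: 32 4α,9β-diol
Product: 33 1β,10β-epoxy-9β-alcohol
Conditions: VO(acac)2 (5 mol%), t-BuOOH (1.2 equiv), CH2Cl2, 0 °C
Reagents that add atoms: tert-butyl hydroperoxide, CC(C)(C)OO
Why: Hydroxyl-directed vanadium-catalysed epoxidation of the (Z)-allylic alcohol: the vanadate ester of the C9 hydroxyl should deliver oxygen to the face of C1=C10 syn to that hydroxyl (the cis-epoxy alcohol typical of medium-ring Z-allylic alcohols), while the isopropenyl group and the electron-poor angelates do not compete.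

Step 21
Reactants: 33 1β,10β-epoxy-9β-alcohol
Product: 34 CNP0281348.1
Conditions: Ac2O, pyridine, DMAP (cat.), 0 °C
Reagents that add atoms: acetic anhydride, CC(=O)OC(C)=O
Why: Acetylation of the secondary C9 alcohol under basic conditions that should leave the epoxide and the tertiary C4 hydroxyl untouched.

**Compound list**

1 | 4-methoxybenzyl alcohol | COc1ccc(CO)cc1 | starting material
2 | allyl bromide | C=CCBr | starting material
3 | allyl 4-methoxybenzyl ether | C=CCOCc1ccc(OC)cc1 | intermediate (not isolated)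
4 | (Z)-prop-1-enyl 4-methoxybenzyl ether | C/C=C\OCc1ccc(OC)cc1 | intermediate
5 | 1,2-dibromopropyl 4-methoxybenzyl ether (racemic anti adduct, one enantiomer drawn) | C[C@H](Br)[C@@H](Br)OCc1ccc(OC)cc1 | intermediate (not isolated)
6 | (Z)-2-bromo-1-(4-methoxybenzyloxy)prop-1-ene (Br cis to O) | C/C(Br)=C/OCc1ccc(OC)cc1 | intermediate
7 | (S)-(+)-carvone | C=C(C)[C@H]1CC=C(C)C(=O)C1 | starting material
8 | potassium cross-conjugated dienolate of 7 (C8=C9–O−) | C=C(C)[C@H]1CC=C(C)C([O-])=C1.[K+] | intermediate (not isolated)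
9 | trans-6-hydroxycarvone, (5R,6R)-6-hydroxy-2-methyl-5-(prop-1-en-2-yl)cyclohex-2-en-1-one (8α-OH) | C=C(C)[C@H]1CC=C(C)C(=O)[C@@H]1O | intermediate
10 | cis-6-(4-methoxyphenoxy)carvone, (5R,6S) (8β-OPMP) | C=C(C)[C@H]1CC=C(C)C(=O)[C@H]1Oc2ccc(OC)cc2 | intermediate
11 | 5α,10α-epoxide of 10 (epoxide trans to isopropenyl and OPMP) | C=C(C)[C@H]1C[C@@H]2O[C@]2(C)C(=O)[C@H]1Oc3ccc(OC)cc3 | intermediate
12 | cyclohex-2-enol with 5α-OH, C9=C10 (10-CH3), 8β-OPMP, 7β-isopropenyl | C=C(C)[C@H]1C[C@H](O)C(C)=C[C@H]1Oc2ccc(OC)cc2 | intermediate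
13 | 4,5-cis-4-(4-methoxyphenoxy)-2-methyl-5-(prop-1-en-2-yl)cyclohex-2-en-1-one | C=C(C)[C@H]1CC(=O)C(C)=C[C@H]1Oc2ccc(OC)cc2 | intermediate
14 | vinylmagnesium bromide | C=C[Mg]Br | starting material
15 | 1-vinylcyclohex-2-enol with 5β-OH, 5α-vinyl, 8β-OPMP, 7β-isopropenyl | C=C(C)[C@H]1C[C@](O)(C=C)C(C)=C[C@H]1Oc2ccc(OC)cc2 | intermediate
16 | 9β,10β-epoxide of 15 (epoxide cis to the 5β-OH) | C=C(C)[C@H]1C[C@](O)(C=C)[C@@]2(C)O[C@H]2[C@H]1Oc3ccc(OC)cc3 | intermediate
17 | cyclohexanone with C5=O, C10 (β-CH3, α-vinyl), 9β-OH, 8β-OPMP, 7β-isopropenyl | C=C(C)[C@H]1CC(=O)[C@](C)(C=C)[C@@H](O)[C@H]1Oc2ccc(OC)cc2 | intermediate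
18 | 9β-TBS ether of 17 | C=C(C)[C@H]1CC(=O)[C@](C)(C=C)[C@@H](O[Si](C)(C)C(C)(C)C)[C@H]1Oc2ccc(OC)cc2 | intermediate
19 | 2-lithio-1-(4-methoxybenzyloxy)prop-1-ene (Li cis to O) | C/C([Li])=C/OCc1ccc(OC)cc1 | intermediate (not isolated)
20 | cyclohexanol with 5β-OH, 5α-[(Z)-1-(4-methoxybenzyloxy)prop-1-en-2-yl], 10β-CH3, 10α-vinyl, 9β-OTBS, 8β-OPMP, 7β-isopropenyl | C=C(C)[C@H]1C[C@](O)(/C(C)=C\OCc2ccc(OC)cc2)[C@](C)(C=C)[C@@H](O[Si](C)(C)C(C)(C)C)[C@H]1Oc3ccc(OC)cc3 | intermediate
21 | potassium alkoxide of 20 | C=C(C)[C@H]1C[C@]([O-])(/C(C)=C\OCc2ccc(OC)cc2)[C@](C)(C=C)[C@@H](O[Si](C)(C)C(C)(C)C)[C@H]1Oc3ccc(OC)cc3.[K+] | intermediate (not isolated)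
22 | potassium enolate of the ten-membered ketone: C4=C5–O− (C3 and C6 trans), (Z)-C1=C10, 3β-OPMB, 9β-OTBS, 8β-OPMP, 7β-isopropenyl | C=C(C)[C@H]1C/C([O-])=C(C)/[C@@H](OCc2ccc(OC)cc2)C/C=C(C)\[C@@H](O[Si](C)(C)C(C)(C)C)[C@H]1Oc3ccc(OC)cc3.[K+] | intermediate (not isolated)
23 | triethylsilyl enol ether of 22 | C=C(C)[C@H]1C/C(O[Si](CC)(CC)CC)=C(C)/[C@@H](OCc2ccc(OC)cc2)C/C=C(C)\[C@@H](O[Si](C)(C)C(C)(C)C)[C@H]1Oc3ccc(OC)cc3 | intermediate
24 | 4,5-epoxide of 23 (oxygen on the 4α face, 5-OTES) | C=C(C)[C@H]1C[C@@]2(O[Si](CC)(CC)CC)O[C@]2(C)[C@@H](OCc3ccc(OC)cc3)C/C=C(C)\[C@@H](O[Si](C)(C)C(C)(C)C)[C@H]1Oc4ccc(OC)cc4 | intermediate (not isolated)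
25 | (Z)-cyclodec-1(10)-en-5-one with 4α-OTES, 4β-CH3, 3β-OPMB, 9β-OTBS, 8β-OPMP, 7β-isopropenyl | C=C(C)[C@H]1CC(=O)[C@](C)(O[Si](CC)(CC)CC)[C@@H](OCc2ccc(OC)cc2)C/C=C(C)\[C@@H](O[Si](C)(C)C(C)(C)C)[C@H]1Oc3ccc(OC)cc3 | intermediate
26 | 5β-alcohol from 25 | C=C(C)[C@H]1C[C@@H](O)[C@](C)(O[Si](CC)(CC)CC)[C@@H](OCc2ccc(OC)cc2)C/C=C(C)\[C@@H](O[Si](C)(C)C(C)(C)C)[C@H]1Oc3ccc(OC)cc3 | intermediate
27 | 5β-acetate of 26 | C=C(C)[C@H]1C[C@@H](OC(C)=O)[C@](C)(O[Si](CC)(CC)CC)[C@@H](OCc2ccc(OC)cc2)C/C=C(C)\[C@@H](O[Si](C)(C)C(C)(C)C)[C@H]1Oc3ccc(OC)cc3 | intermediate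
28 | 3β,8β-diol (5β-OAc, 4α-OTES, 9β-OTBS) | C=C(C)[C@H]1C[C@@H](OC(C)=O)[C@](C)(O[Si](CC)(CC)CC)[C@@H](O)C/C=C(C)\[C@@H](O[Si](C)(C)C(C)(C)C)[C@H]1O | intermediate
29 | angelic acid, (Z)-2-methylbut-2-enoic acid | C/C=C(/C)C(=O)O | starting material
30 | angelic 2,4,6-trichlorobenzoic anhydride | C/C=C(/C)C(=O)OC(=O)c1c(Cl)cc(Cl)cc1Cl | intermediate (not isolated)
31 | 3β,8β-bis-angelate of 28 | C=C(C)[C@H]1C[C@@H](OC(C)=O)[C@](C)(O[Si](CC)(CC)CC)[C@@H](OC(=O)/C(C)=C\C)C/C=C(C)\[C@@H](O[Si](C)(C)C(C)(C)C)[C@H]1OC(=O)/C(C)=C\C | intermediate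
32 | 4α,9β-diol (5β-OAc, 3β,8β-di-O-angeloyl, (Z)-C1=C10) | C=C(C)[C@H]1C[C@@H](OC(C)=O)[C@](C)(O)[C@@H](OC(=O)/C(C)=C\C)C/C=C(C)\[C@@H](O)[C@H]1OC(=O)/C(C)=C\C | intermediate
33 | 1β,10β-epoxide of 32 (9β-OH free) | C=C(C)[C@H]1C[C@@H](OC(C)=O)[C@](C)(O)[C@@H](OC(=O)/C(C)=C\C)C[C@H]2O[C@@]2(C)[C@@H](O)[C@H]1OC(=O)/C(C)=C\C | intermediate
34 | CNP0281348.1, (1R,3S,4S,5R,7R,8S,9S,10R)-5,9-diacetoxy-3,8-bis(angeloyloxy)-1,10-epoxy-4-hydroxygermacr-11-ene (numbering as in the remarks) | C=C(C)[C@H]1C[C@@H](OC(C)=O)[C@](C)(O)[C@@H](OC(=O)/C(C)=C\C)C[C@H]2O[C@@]2(C)[C@@H](OC(C)=O)[C@H]1OC(=O)/C(C)=C\C | target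

**Step count.** Total: 21 steps. Longest linear sequence: 19 steps (steps 3–21, from (S)-carvone 7); steps 1–2 make the side-chain reagent 6.

**Steps most likely to fail**

1. Step 13. The β-alkoxy enolate may lose PMB-oxide (E1cB) before it is silylated, or the alkoxide may fragment and recombine and so erode the chair transfer. The fallback avoids the enolate altogether. It sets out from 20, which is silylated at the tertiary hydroxyl (Et3SiOTf, 2,6-lutidine) to the triethylsilyl ether of 20, F1. Thermolysis of F1 (base-washed glass, 1,2-dichlorobenzene, about 180 °C) is a neutral silyloxy-Cope rearrangement through the same cis-fused chair and should give the silyl enol ether directly, so the route is rejoined at 23.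

2. Step 14. The dioxirane may attack the wrong face of the enol ether if the ring does not adopt the A(1,3)-minimised conformation, which would put the new oxygen on the 4β face. The fallback replaces substrate control by reagent control. It sets out from 23, which is submitted to asymmetric dihydroxylation (catalytic osmium with the matching member of the (DHQD)2PHAL/(DHQ)2PHAL ligand pair, found by screening both); the enol ether is the most electron-rich olefin present. Collapse of the osmylated hemiketal should give the 4α-hydroxy ketone F2, and silylation (Et3SiOTf, 2,6-lutidine) returns to the route at 25.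

3. Step 15. Hydride may be delivered to the wrong face of the C5 carbonyl group, because the medium ring may not place the C3–C4 bond perpendicular as assumed. The fallback replaces facial selectivity by chelate-controlled reduction followed by an invertive substitution. It sets out from 25: removal of the TES group (PPTS, MeOH) gives the ketol F2, and chelation-controlled reduction (Zn(BH4)2, Et2O) should give the 4α,5α-diol F3. This is closed to the 4,5-cyclic sulfate F4 (1,1′-sulfonyldiimidazole, NaH, THF). Caesium acetate in DMF should open F4 at the secondary carbon C5 with inversion to the caesium 4-sulfate 5β-acetate F5, which is hydrolysed without isolation (cat. H2SO4, moist THF) to the 4α-hydroxy 5β-acetate F6. Silylation of the tertiary hydroxyl (Et3SiOTf, 2,6-lutidine) rejoins the route at 27.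

**Further compounds**

F1 | step 13 | triethylsilyl ether of 20 (5β-OTES) | C=C(C)[C@H]1C[C@](O[Si](CC)(CC)CC)(/C(C)=C\OCc2ccc(OC)cc2)[C@](C)(C=C)[C@@H](O[Si](C)(C)C(C)(C)C)[C@H]1Oc3ccc(OC)cc3
F2 | step 14 | 4α-hydroxy ketone (25 without the TES group) | C=C(C)[C@H]1CC(=O)[C@](C)(O)[C@@H](OCc2ccc(OC)cc2)C/C=C(C)\[C@@H](O[Si](C)(C)C(C)(C)C)[C@H]1Oc3ccc(OC)cc3
F3 | step 15 | 4α,5α-diol (C5 epimer of desilylated 26) | C=C(C)[C@H]1C[C@H](O)[C@](C)(O)[C@@H](OCc2ccc(OC)cc2)C/C=C(C)\[C@@H](O[Si](C)(C)C(C)(C)C)[C@H]1Oc3ccc(OC)cc3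
F4 | step 15 | 4α,5α-cyclic sulfate of F3 | C=C(C)[C@H]1C[C@@H]2OS(=O)(=O)O[C@]2(C)[C@@H](OCc3ccc(OC)cc3)C/C=C(C)\[C@@H](O[Si](C)(C)C(C)(C)C)[C@H]1Oc4ccc(OC)cc4
F5 | step 15 | caesium 4α-sulfate of the 5β-acetate (not isolated) | C=C(C)[C@H]1C[C@@H](OC(C)=O)[C@](C)(OS(=O)(=O)[O-])[C@@H](OCc2ccc(OC)cc2)C/C=C(C)\[C@@H](O[Si](C)(C)C(C)(C)C)[C@H]1Oc3ccc(OC)cc3.[Cs+]
F6 | step 15 | 4α-hydroxy 5β-acetate (27 without the TES group) | C=C(C)[C@H]1C[C@@H](OC(C)=O)[C@](C)(O)[C@@H](OCc2ccc(OC)cc2)C/C=C(C)\[C@@H](O[Si](C)(C)C(C)(C)C)[C@H]1Oc3ccc(OC)cc3
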